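## The problem

Compound 23 is a labdane: a trans-fused decalin (ring A = C1–C5 and C10, ring B = C5–C10, labdane numbering throughout) whose ring A is a bare gem-dimethylcyclohexane. Ring B carries everything else: the tetrasubstituted C8=C9 alkene with the C8 methyl and the C11–C15 side chain, an allylic 7α-hydroxyl and a 6β-acetate. Of the four stereocentres (5S, 6S, 7S, 10S), C5 and the quaternary C10 fix the ring fusion and cannot be corrected once ring A is closed, so they must come first. They can then control C6 and C7, because the axial methyls on C10 and C4 close the β face of ring B and send reagents to the α face. The C6 and C7 oxygens are trans-diaxial and the acetate sits on the more hindered one (6β, syn-axial to two methyls), so it cannot be installed by selective acylation of a free diol. The side chain ends in a Z-trisubstituted allylic alcohol whose geometry must be carried in intact; like the allylic C7 carbinol, it ionises under strong acid, and the acetate excludes strong bases and nucleophiles late in the route. The enabling feature is that ring B is (R)-carvone (4): its stereocentre is C5 in the correct absolute sense, its isopropenyl carbon is C4, its carbonyl is C9, its enone carbons are C8 (with the methyl) and C7, and its α'-carbon is C10. Ring A then needs only a methyl and a three-carbon arm (C1–C3) on C10 and one bond, C3–C4; the C4 isopropenyl group is the kind of electron-rich 1,1-disubstituted alkene that accepts a hydrogen atom from an iron hydride to give the C4 tertiary radical and the second C4 methyl.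

## Retrosynthesis

**O-acyl and O-silyl bonds (23 ⇐ 22 ⇐ 21 ⇐ 20).** The acetate is on the least accessible hydroxyl, so the order is forced: mask the 7α-hydroxyl of diol 20 as a triethylsilyl ether (21), acetylate the remaining 6β-hydroxyl (22), then remove both silyl groups. Selective acylation of a triol would give the wrong ester. The forward steps need only the steric difference between C7-OH and C6-OH and a fluoride source that spares the acetate.

**C2–S bond (20 ⇐ 19).** The phenylsulfonyl group that steers the ring-A closure is cut here and not directly after the cyclisation. Every electron-transfer reagent that cleaves an alkyl aryl sulfone reduces a conjugated enone first, and ring B remains an enone from 9 to 11. In 19 the carbonyl has been consumed, so desulfonylation costs one step with no redox detour. The price is that 9–11, 18 and 19 are C2-epimer mixtures.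

**C7–O bond by 1,3-transposition (19 ⇐ 18).** The 7α-hydroxyl and the C8=C9 alkene are traced to the tertiary allylic alcohol 18 (oxygen on C9, alkene C7=C8). This is preferred to oxidising C7 of a preformed C8=C9 alkene, which would give the 7β-alcohol on hydride reduction of a 7-ketone. The forward step must capture the C7–C8–C9 allyl cation at C7 on the α face; the axial 6β-hydroxyl and the C10 methyl block the β face.

**C9–C11 bond (18 ⇐ 11 + 15, through 16 and 17).** Cutting between ring and chain gives the hindered, non-enolisable C9 ketone 11 and a homoallylic organometallic from bromide 15. Cutting further along the chain would require building the Z alkene late. The forward addition needs a non-basic organocerium reagent (17) and tolerates the free 6β-hydroxyl at the cost of one sacrificial equivalent. The C9 configuration is irrelevant.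

**Side chain (15 ⇐ 14 ⇐ 13 ⇐ 12).** The Z geometry comes from lactone 12, where the carbonyl (future C15) and the O–CH2CH2 arm (future C11–C12) are held cis across the ring alkene. Alkyl–oxygen cleavage by bromide gives 13 with the two ends differentiated; reduction and silylation give 15. The forward requirement is that the geometry survives ring opening.

**C6–O bond (11 ⇐ 10 ⇐ 9).** The 6β-oxygen is traced through ene-dione 10 to the γ-methylene of enone 9. Going through the ketone is preferred to direct γ-hydroxylation, which would deliver oxygen from the open α face (6α). Hydride addition to 10 from that same α face gives the required 6β-alcohol. The forward steps must oxidise the only γ-CH2 and then discriminate C6=O from the more hindered C9=O.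

**C3–C4 bond, the key cut (9 ⇐ 8).** Ring A is opened between C3 and C4, giving carvone derivative 8 with an isopropenyl group on C5 and a 2-(phenylsulfonyl)allyl arm on C10. This cut is preferred to C1–C10 or C4–C5 because it forms no stereocentre: the ring fusion is already fixed by C5 and C10, and the gem-dimethyl carbon arises from hydrogen-atom transfer. The sulfone polarises the acceptor so that the C4 radical attacks the terminal C3 (six-membered ring) and not C2.

**C1–C10 and C10–CH3 bonds (8 ⇐ 6 + 3; 6 ⇐ 4; 3 ⇐ 2 ⇐ 1).** Both C10 substituents are α'-alkylations of 4 through enolates 5 and 7, methyl first so that the larger electrophile enters second, anti to the isopropenyl group. Bromide 3 is traced to vinyl sulfone 1 through alcohol 2, because this places sulfur on the central carbon of the arm (C2).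

## Roads not taken

**Alternative 1:** The cut is C4–C5 and C9–C10, opening both rings to the acyclic geranyl-type β-keto ester A1. In the forward step a chiral proton donor built from SnCl4 and a BINOL monoether would protonate the terminal alkene, and the internal alkene and the enol carbon would close rings A and B to the trans-decalin β-keto ester A2.
- Merits: both rings, C5, C10 and the C9–C11 bond form in one step from a precursor made by two alkylations, and ring A needs no activating group.
- Weak points: face-selective protonation with a β-keto ester terminator is the least secure member of this reaction class. A2 has oxygen only at C8: the C8 methyl must be added to a hindered ketone, the C9 ester must be excised to reveal C8=C9 with regiochemical ambiguity, and C6 is an unactivated methylene remote from any handle.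
- Comparison: this road is shorter to the carbon skeleton and avoids the sulfone. The chosen plan sets against it an absolute configuration taken from 4 and a ring-B enone that becomes carbonyls at C6 and C9 in two steps.

**Alternative 2:** The cut is C5–C6 and C9–C10. Amide A3 (from the auxiliary enantiomer giving the drawn configuration of A5) would be turned into a keteniminium ion with triflic anhydride and a hindered pyridine and added [2+2] to 1,3,3-trimethylcyclohexene A4, giving after hydrolysis the cis-fused 2-isopropenylcyclobutanone A5. A 1,3-acyl shift would then enlarge the four-membered ring to ring B.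
- Merits: convergent, ring A is bought complete, and after ring expansion the C6 carbonyl, C8 methyl, C8=C9 alkene and chain stub are all in place. The endgame would be shorter than the one adopted here.
- Weak points: the cycloaddition must join a fully substituted keteniminium carbon to a trisubstituted alkene flanked by a gem-dimethyl carbon, creating the quaternary C10. An α-alkenyl keteniminium has other reaction channels. Absolute control rests on a remote C2-symmetric auxiliary acting on an achiral alkene. The cis fusion must be epimerised at C5 through the C6 ketone, with an uncertain equilibrium next to the C4 methyls.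
- Comparison: the chosen plan offers a key step that forms no stereocentre and a trans fusion fixed in advance.

**Alternative 3:** The cut is C1–C10 and C4–C5. 2,6-Dimethyl-1,4-benzoquinone A6 and 4-methylpenta-1,3-diene A7 would combine under a chiral oxazaborolidinium catalyst to the cis-fused ene-dione A8.
- Merits: one catalytic enantioselective step from two commercial compounds reaches a bicycle with both ring-B carbonyls and the C7=C8 alkene. This is the array that the chosen route reaches only at 10, so this road would be several steps shorter.
- Weak points: A7 carries a cis methyl on its reacting terminus, so its s-cis conformer is poorly populated and forcing conditions would cost selectivity. The adduct is cis-fused and needs C5 epimerisation. The C2=C3 alkene must be hydrogenated in the presence of the far more reducible ene-dione alkene.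
- Comparison: the chosen plan offers a secured trans fusion, a saturated ring A and no sluggish diene.

Key step: step 5

Remarks on the chemistry: (a) α is the face opposite the C10 methyl. (b) Compound 6 is used as its epimer mixture at the methylated carbon, and 9–11, 18 and 19 as epimer mixtures at the sulfone-bearing C2 (drawn without configuration); both centres are erased later (steps 4 and 13). (c) LiN(i-Pr)2 is taken as the commercial solution.

Step 1
Reactants: 1 phenyl vinyl sulfone
Product: 2 2-(phenylsulfonyl)prop-2-en-1-ol
Conditions: aq. CH2O (37%), DABCO (0.5 equiv), THF, 23 °C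
Reagents that add atoms: formaldehyde, C=O
Why: Morita–Baylis–Hillman reaction: DABCO adds to the vinyl sulfone and the α-sulfonyl carbanion is hydroxymethylated, which places sulfur on the central carbon of the future C1–C3 arm.

Step 2
Reactants: 2 2-(phenylsulfonyl)prop-2-en-1-ol
Product: 3 3-bromo-2-(phenylsulfonyl)prop-1-ene
Conditions: PBr3, Et2O, 0 °C
Reagents that add atoms: phosphorus tribromide, BrP(Br)Br
Why: Conversion of a primary allylic alcohol into the bromide; direct and allylically transposed substitution give the same constitution, so regiochemistry is not at issue.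

Step 3
Reactants: 4 (R)-(−)-carvone
Product: 6 6-methylcarvone (epimer mixture at the new centre), via lithium enolate 5 (not isolated)
Conditions: LiN(i-Pr)2, THF, −78 °C; MeI, −78 → 0 °C
Reagents that add atoms: iodomethane, CI
Why: Kinetic α'-deprotonation of the enone and SN2 methylation of the cross-conjugated enolate; the new centre forms as an epimer mixture, which does not matter because step 4 planarises it again.

Step 4
Reactants: 6 6-methylcarvone; 3 3-bromo-2-(phenylsulfonyl)prop-1-ene
Product: 8 (5S,6S)-2,6-dimethyl-6-[2-(phenylsulfonyl)prop-2-en-1-yl]-5-(prop-1-en-2-yl)cyclohex-2-en-1-one, via lithium enolate 7 (not isolated)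
Conditions: LiN(i-Pr)2, THF, −78 → −10 °C; DMPU; 3 (1.5 equiv), −78 → −30 °C
Reagents that add atoms: none
Why: Enolate alkylation by addition–elimination (SN2') on the bromomethyl vinyl sulfone, whose reacting terminus is an unhindered CH2. The tetrasubstituted enolate is attacked axially on the face anti to the pseudo-axial isopropenyl group, the established sense of carvone α'-dialkylation, so the arm enters trans to it and C10 gets the configuration that predetermines a trans ring fusion.

Step 5
Reactants: 8 (5S,6S)-2,6-dimethyl-6-[2-(phenylsulfonyl)prop-2-en-1-yl]-5-(prop-1-en-2-yl)cyclohex-2-en-1-one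
Product: 9 2ξ-(phenylsulfonyl)-11-nordrim-7-en-9-one (trans-decalin, 5α-H, 10β-CH3, C2 epimers)
Conditions: Fe(acac)3 (0.5 equiv), PhSiH3 (2.5 equiv, slow addition), EtOH/ethylene glycol 5:1, 0.02 M, 60 °C
Reagents that add atoms: none
Why: Fe(acac)3 and PhSiH3 in ethanol generate a hydride of trivalent iron that transfers a hydrogen atom to the CH2 terminus of the isopropenyl group, creating the second C4 methyl and the C4 tertiary radical. This nucleophilic radical adds to the unsubstituted terminus C3 of the vinyl sulfone (6-endo-trig closure of ring A, forming C3–C4), and the α-sulfonyl radical at C2 is reduced by divalent iron and protonated by ethanol. The closest known reaction type is the iron-hydride reductive coupling of unactivated alkenes with vinyl sulfones and its intramolecular Giese-type variants; the regiochemistry mirrors tin-hydride cyclisations of hex-5-enyl radicals with an electron-withdrawing group on C5, which close 6-endo. No stereocentre of the target is formed: C4 carries two identical methyls, the trans fusion is fixed by C5 (from 4) and C10 (from step 4) whose reacting arms are both equatorial on ring B, and C2 forms as an epimer mixture that step 13 erases. The step needs hydrogen-atom transfer to the isopropenyl group and not to the enone or vinyl sulfone alkenes (the terminal, electron-rich 1,1-disubstituted alkene is the most accessible site), 6-endo over 5-exo closure (5-exo would attack the fully substituted sulfonyl-bearing C2, join two quaternary carbons and leave a primary radical), and cyclisation before the C4 radical is reduced (slow silane addition keeps the hydride concentration low).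

Step 6
Reactants: 9 2ξ-(phenylsulfonyl)-11-nordrim-7-en-9-one
Product: 10 2ξ-(phenylsulfonyl)-11-nordrim-7-ene-6,9-dione
Conditions: Pd(OH)2 on carbon (5 mol %), t-BuOOH (5 equiv), K2CO3 (0.25 equiv), CH2Cl2, 4 → 23 °C
Reagents that add atoms: tert-butyl hydroperoxide, CC(C)(C)OO
Why: Known γ-oxidation of an α,β-enone to the 1,4-ene-dione by peroxidation of the γ-methylene and elimination; C6 is the only γ-CH2 because C10 is quaternary, and the sulfone and ring A are inert.

Step 7
Reactants: 10 2ξ-(phenylsulfonyl)-11-nordrim-7-ene-6,9-dione
Product: 11 6β-hydroxy-2ξ-(phenylsulfonyl)-11-nordrim-7-en-9-one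
Conditions: NaBH4 (1.0 equiv), CeCl3·7H2O, MeOH/CH2Cl2, −78 °C
Reagents that add atoms: none
Why: Luche 1,2-reduction; the C6 carbonyl is the less hindered one (C9 lies between quaternary C10 and methyl-bearing C8, the carbonyl that reacts last in ketoisophorone-type ene-diones). Hydride arrives from the α face, opposite the axial C10 and C4 methyls, giving the axial 6β-alcohol.

Step 8
Reactants: 12 4-methyl-5,6-dihydro-2H-pyran-2-one
Product: 13 ethyl (2Z)-5-bromo-3-methylpent-2-enoate
Conditions: HBr (gas, sat.), EtOH, 0 → 23 °C
Reagents that add atoms: hydrogen bromide, Br; ethanol, CCO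
Why: Acid-mediated alkyl–oxygen cleavage of the lactone by bromide with Fischer esterification in the same pot; the alkene is Z because carbonyl and CH2CH2 arm were held cis in the ring.

Step 9
Reactants: 13 ethyl (2Z)-5-bromo-3-methylpent-2-enoate
Product: 14 (2Z)-5-bromo-3-methylpent-2-en-1-ol
Conditions: i-Bu2AlH (2.2 equiv), CH2Cl2, −78 °C; aq. potassium sodium tartrate
Reagents that add atoms: none
Why: 1,2-Reduction of the conjugated ester to the allylic alcohol; the primary bromide and the alkene geometry are untouched at −78 °C.

Step 10
Reactants: 14 (2Z)-5-bromo-3-methylpent-2-en-1-ol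
Product: 15 {[(2Z)-5-bromo-3-methylpent-2-en-1-yl]oxy}(tert-butyl)diphenylsilane
Conditions: t-BuPh2SiCl, imidazole, CH2Cl2, 0 → 23 °C
Reagents that add atoms: tert-butyl(chloro)diphenylsilane, CC(C)(C)[Si](Cl)(c1ccccc1)c1ccccc1
Why: Silylation of the primary alcohol under weakly basic conditions, which avoids intramolecular O-alkylation to a dihydropyran; the tert-butyldiphenylsilyl ether withstands Grignard formation and the aqueous acid of step 12.

Step 11
Reactants: 15 {[(2Z)-5-bromo-3-methylpent-2-en-1-yl]oxy}(tert-butyl)diphenylsilane; 11 6β-hydroxy-2ξ-(phenylsulfonyl)-11-nordrim-7-en-9-one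
Product: 18 (13Z)-15-(tert-butyldiphenylsilyloxy)-2ξ-(phenylsulfonyl)labda-7,13-diene-6β,9-diol (9-OH β, chain α expected), via Grignard reagent 16 (not isolated), via organocerium reagent 17 (not isolated)
Conditions: 15 (3 equiv), Mg, THF, 23 °C; anhydrous CeCl3 (3 equiv), THF, −78 °C; then 11, −78 → 0 °C; aq. NH4Cl
Reagents that add atoms: none
Why: Grignard formation, transmetalation to the weakly basic organocerium reagent and 1,2-addition to the hindered, non-enolisable C9 ketone; the first equivalent is consumed by the 6β-hydroxyl. Attack anti to the axial C10 methyl is expected, but the C9 configuration is erased in step 12.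

Step 12
Reactants: 18 (13Z)-15-(tert-butyldiphenylsilyloxy)-2ξ-(phenylsulfonyl)labda-7,13-diene-6β,9-diol
Product: 19 (13Z)-15-(tert-butyldiphenylsilyloxy)-2ξ-(phenylsulfonyl)labda-8,13-diene-6β,7α-diol
Conditions: p-TsOH·H2O (10 mol %), THF/H2O 4:1, 0 → 23 °C
Reagents that add atoms: water, O
Why: Acid-catalysed 1,3-transposition of a tertiary allylic alcohol (SN1' hydration): ionisation at C9 gives the C7–C8–C9 allyl cation, and capture at C7 is favoured because it yields the tetrasubstituted C8=C9 alkene. The new C7 centre is set by axial attack on the α face, anti to the axial 6β-hydroxyl and the C10 methyl; participation of the 6β-oxygen as a 6β,7β-epoxide, reopened at C7 with inversion, leads to the same 7α-alcohol.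

Step 13
Reactants: 19 (13Z)-15-(tert-butyldiphenylsilyloxy)-2ξ-(phenylsulfonyl)labda-8,13-diene-6β,7α-diol
Product: 20 (13Z)-15-(tert-butyldiphenylsilyloxy)labda-8,13-diene-6β,7α-diol
Conditions: 6% Na(Hg), Na2HPO4, MeOH/THF, −20 → 0 °C
Reagents that add atoms: none
Why: Reductive desulfonylation by electron transfer to the aryl sulfone, C–S cleavage and protonation; it is feasible here because no enone remains, and both C2 epimers converge on one compound.

Step 14
Reactants: 20 (13Z)-15-(tert-butyldiphenylsilyloxy)labda-8,13-diene-6β,7α-diol
Product: 21 (13Z)-15-(tert-butyldiphenylsilyloxy)-7α-(triethylsilyloxy)labda-8,13-dien-6β-ol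
Conditions: Et3SiCl (1.1 equiv), imidazole, CH2Cl2, −20 → 0 °C
Reagents that add atoms: chlorotriethylsilane, CC[Si](Cl)(CC)CC
Why: Sterically controlled monosilylation: the allylic 7α-hydroxyl faces only a syn-axial hydrogen, whereas the 6β-hydroxyl is flanked by the axial C4 and C10 methyls and should not react at low temperature.

Step 15
Reactants: 21 (13Z)-15-(tert-butyldiphenylsilyloxy)-7α-(triethylsilyloxy)labda-8,13-dien-6β-ol
Product: 22 (13Z)-15-(tert-butyldiphenylsilyloxy)-7α-(triethylsilyloxy)labda-8,13-dien-6β-yl acetate
Conditions: Ac2O, DMAP, pyridine, 50 °C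
Reagents that add atoms: acetic anhydride, CC(=O)OC(C)=O
Why: DMAP-catalysed acetylation of the only free hydroxyl; forcing conditions are acceptable because both other oxygens are silylated.

Step 16
Reactants: 22 (13Z)-15-(tert-butyldiphenylsilyloxy)-7α-(triethylsilyloxy)labda-8,13-dien-6β-yl acetate
Product: 23 (13Z)-7α,15-dihydroxylabda-8,13-dien-6β-yl acetate (target, 5S,6S,7S,10S)
Conditions: Bu4NF, AcOH (1:1), THF, 0 → 23 °C
Reagents that add atoms: none
Why: Fluoride cleavage of both silyl ethers, buffered with acetic acid to spare the ester; acetyl migration from O6 to O7 is disfavoured because the two oxygens are trans-diaxial and cannot share a five-membered orthoester.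

## Compound list

1 | phenyl vinyl sulfone | C=CS(=O)(=O)c1ccccc1 | starting material
2 | 2-(phenylsulfonyl)prop-2-en-1-ol | C=C(CO)S(=O)(=O)c1ccccc1 | intermediate
3 | 3-bromo-2-(phenylsulfonyl)prop-1-ene | C=C(CBr)S(=O)(=O)c1ccccc1 | intermediate
4 | (R)-(−)-carvone | C=C(C)[C@@H]1CC=C(C)C(=O)C1 | starting material
5 | lithium α'-enolate of carvone (not isolated) | C=C(C)[C@@H]1CC=C(C)C(O[Li])=C1 | intermediate
6 | 6-methylcarvone, (5R)-2,6-dimethyl-5-(prop-1-en-2-yl)cyclohex-2-en-1-one, epimer mixture at C6 | C=C(C)[C@@H]1CC=C(C)C(=O)C1C | intermediate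
7 | tetrasubstituted lithium enolate of 6 (not isolated) | C=C(C)[C@@H]1CC=C(C)C(O[Li])=C1C | intermediate
8 | (5S,6S)-2,6-dimethyl-6-[2-(phenylsulfonyl)prop-2-en-1-yl]-5-(prop-1-en-2-yl)cyclohex-2-en-1-one (arm anti to isopropenyl) | O=C1C(C)=CC[C@@H](C(C)=C)[C@]1(C)CC(=C)S(=O)(=O)c2ccccc2 | intermediate
9 | 2ξ-(phenylsulfonyl)-11-nordrim-7-en-9-one (trans-fused, 5α-H, 10β-CH3, C2 epimers) | O=C1C(C)=CC[C@H]2C(C)(C)CC(S(=O)(=O)c3ccccc3)C[C@]12C | intermediate
10 | 2ξ-(phenylsulfonyl)-11-nordrim-7-ene-6,9-dione | O=C1C(C)=CC(=O)[C@H]2C(C)(C)CC(S(=O)(=O)c3ccccc3)C[C@]12C | intermediate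
11 | 6β-hydroxy-2ξ-(phenylsulfonyl)-11-nordrim-7-en-9-one | O=C1C(C)=C[C@@H](O)[C@H]2C(C)(C)CC(S(=O)(=O)c3ccccc3)C[C@]12C | intermediate
12 | 4-methyl-5,6-dihydro-2H-pyran-2-one | CC1=CC(=O)OCC1 | starting material
13 | ethyl (2Z)-5-bromo-3-methylpent-2-enoate | BrCC/C(C)=C\C(=O)OCC | intermediate
14 | (2Z)-5-bromo-3-methylpent-2-en-1-ol | BrCC/C(C)=C\CO | intermediate
15 | {[(2Z)-5-bromo-3-methylpent-2-en-1-yl]oxy}(tert-butyl)diphenylsilane | BrCC/C(C)=C\CO[Si](c1ccccc1)(c1ccccc1)C(C)(C)C | intermediate
16 | Grignard reagent from 15, bromo{(3Z)-5-[(tert-butyldiphenylsilyl)oxy]-3-methylpent-3-en-1-yl}magnesium (not isolated) | Br[Mg]CC/C(C)=C\CO[Si](c1ccccc1)(c1ccccc1)C(C)(C)C | intermediate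
17 | organocerium reagent, dichloro{(3Z)-5-[(tert-butyldiphenylsilyl)oxy]-3-methylpent-3-en-1-yl}cerium (not isolated) | Cl[Ce](Cl)CC/C(C)=C\CO[Si](c1ccccc1)(c1ccccc1)C(C)(C)C | intermediate
18 | (13Z)-15-(tert-butyldiphenylsilyloxy)-2ξ-(phenylsulfonyl)labda-7,13-diene-6β,9-diol (9-OH β, side chain α) | O[C@@]1(CC/C(C)=C\CO[Si](c3ccccc3)(c3ccccc3)C(C)(C)C)C(C)=C[C@@H](O)[C@H]2C(C)(C)CC(S(=O)(=O)c3ccccc3)C[C@]12C | intermediate
19 | (13Z)-15-(tert-butyldiphenylsilyloxy)-2ξ-(phenylsulfonyl)labda-8,13-diene-6β,7α-diol | O[C@@H]1[C@@H](O)C(C)=C(CC/C(C)=C\CO[Si](c3ccccc3)(c3ccccc3)C(C)(C)C)[C@@]2(C)CC(S(=O)(=O)c3ccccc3)CC(C)(C)[C@H]12 | intermediate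
20 | (13Z)-15-(tert-butyldiphenylsilyloxy)labda-8,13-diene-6β,7α-diol | O[C@@H]1[C@@H](O)C(C)=C(CC/C(C)=C\CO[Si](c3ccccc3)(c3ccccc3)C(C)(C)C)[C@@]2(C)CCCC(C)(C)[C@H]12 | intermediate
21 | (13Z)-15-(tert-butyldiphenylsilyloxy)-7α-(triethylsilyloxy)labda-8,13-dien-6β-ol | O[C@@H]1[C@@H](O[Si](CC)(CC)CC)C(C)=C(CC/C(C)=C\CO[Si](c3ccccc3)(c3ccccc3)C(C)(C)C)[C@@]2(C)CCCC(C)(C)[C@H]12 | intermediate
22 | (13Z)-15-(tert-butyldiphenylsilyloxy)-7α-(triethylsilyloxy)labda-8,13-dien-6β-yl acetate | CC(=O)O[C@@H]1[C@@H](O[Si](CC)(CC)CC)C(C)=C(CC/C(C)=C\CO[Si](c3ccccc3)(c3ccccc3)C(C)(C)C)[C@@]2(C)CCCC(C)(C)[C@H]12 | intermediate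
23 | (13Z)-7α,15-dihydroxylabda-8,13-dien-6β-yl acetate, (5S,6S,7S,10S), CNP0183298.2 | CC(=O)O[C@@H]1[C@@H](O)C(C)=C(CC/C(C)=C\CO)[C@@]2(C)CCCC(C)(C)[C@H]12 | target

## Step count and least certain steps

Total: 16 steps. Longest linear sequence: 12 steps from 1 (steps 1, 2, 4–7 and 11–16). The branch from 4 (steps 3–7 and 11–16) and the side-chain branch from 12 (steps 8–16) are shorter.

**Step 5 (key step).** The C4 radical may be reduced before it cyclises (net hydrogenation of the isopropenyl group), or hydrogen-atom transfer may occur at the vinyl sulfone or enone alkene, because all three alkenes compete for the same hydride. Fallback: from 8, Markovnikov addition of HBr to the isopropenyl group (HBr in AcOH, 0 °C, the conditions that convert carvone into its hydrobromide) would give the tertiary bromide F1. Bu3SnH and AIBN in benzene at 80 °C under syringe-pump dilution would then generate the same C4 radical by bromine abstraction and close it onto the vinyl sulfone in a tin-hydride Giese cyclisation, returning to the route at 9.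

**Step 4.** The enolate may be consumed by proton transfer or by conjugate addition to the product vinyl sulfone (oligomerisation), since electrophile and product are both Michael acceptors; facial selectivity may also erode with this larger electrophile. Fallback: from 6 (through enolate 7), alkylation with 2,3-dibromopropene, a standard electrophile for this enolate, would give the 2-bromoallyl ketone F2. Coupling of its vinyl bromide with PhSO2Na under CuI/L-proline catalysis in DMSO at 90 °C would install the sulfone and return to 8.

**Step 6.** Oxidation at the hindered C6 methylene may be slow or overrun, and the carbonate may epimerise C5 once it is α to the new carbonyl. Fallback: from 9, t-BuMe2SiOTf and Et3N would give the silyl dienol ether F3. Buffered mCPBA (NaHCO3, CH2Cl2, −20 °C) attacks the diene terminus C6, as with steroidal 3,5-dienol ethers, to give the γ-hydroxy enone F4 (either C6 epimer), and Dess–Martin periodinane would oxidise it to 10.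

**Step 7.** Discrimination between the two carbonyls may be poor, or conjugate reduction of the ene-dione may compete. Fallback: from 10, both carbonyls would be reduced with excess NaBH4/CeCl3 to the 7-ene-6β,9β-diol F5. MnO2 in CH2Cl2 would then oxidise only the quasi-equatorial C9 carbinol, whose axial C–H is aligned with the alkene, and leave the axial, shielded 6β-carbinol, returning to 11.

**Step 8.** Geometric purity may be lost through reversible addition of HBr across the β,β-disubstituted enoate after ring opening. Fallback: from 12, t-BuOK in THF would open the ring by vinylogous β-elimination to (2Z)-3-methylpenta-2,4-dienoic acid F6. LiAlH4 would reduce it to (2Z)-3-methylpenta-2,4-dien-1-ol F7, and silylation as in step 10 would give the silyl ether F8. 9-BBN followed by NaOH/H2O2 would hydroborate only the monosubstituted alkene to the homoallylic alcohol F9, and CBr4/PPh3 would convert it into 15.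

**Step 12.** The allyl cation may lose a proton (diene formation) instead of being captured, capture may occur partly on the β face, or the side-chain allylic silyl ether may ionise if the acid is too strong. Fallback: from 11, Et3SiOTf and 2,6-lutidine would give the silyl ether F10, and addition of 17 as in step 11 would give the tertiary carbinol F11. Oxidative 1,3-transposition with pyridinium chlorochromate (Babler–Dauben oxidation) would give the 8-en-7-one F12, and HF·pyridine would free the α-hydroxy enone F13. Me4NBH(OAc)3 in AcOH/MeCN would then deliver hydride intramolecularly from the 6β-oxygen to the β face of the C7 carbonyl and give the trans-diol 19.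

## Further compounds

F1 | step 5 | (5R,6S)-5-(2-bromopropan-2-yl)-2,6-dimethyl-6-[2-(phenylsulfonyl)prop-2-en-1-yl]cyclohex-2-en-1-one | O=C1C(C)=CC[C@@H](C(C)(C)Br)[C@]1(C)CC(=C)S(=O)(=O)c2ccccc2
F2 | step 4 | 6-(2-bromoprop-2-en-1-yl)-2,6-dimethyl-5-(prop-1-en-2-yl)cyclohex-2-en-1-one (bromoallyl arm anti to isopropenyl) | O=C1C(C)=CC[C@@H](C(C)=C)[C@]1(C)CC(Br)=C
F3 | step 6 | 9-(tert-butyldimethylsilyloxy)-2ξ-(phenylsulfonyl)-11-nordrima-6,8-diene | CC(C)(C)[Si](C)(C)OC1=C(C)C=C[C@H]2C(C)(C)CC(S(=O)(=O)c3ccccc3)C[C@]12C
F4 | step 6 | 6ξ-hydroxy-2ξ-(phenylsulfonyl)-11-nordrim-7-en-9-one | O=C1C(C)=CC(O)[C@H]2C(C)(C)CC(S(=O)(=O)c3ccccc3)C[C@]12C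
F5 | step 7 | 2ξ-(phenylsulfonyl)-11-nordrim-7-ene-6β,9β-diol | O[C@H]1C(C)=C[C@@H](O)[C@H]2C(C)(C)CC(S(=O)(=O)c3ccccc3)C[C@]12C
F6 | step 8 | (2Z)-3-methylpenta-2,4-dienoic acid | C=C/C(C)=C\C(=O)O
F7 | step 8 | (2Z)-3-methylpenta-2,4-dien-1-ol | C=C/C(C)=C\CO
F8 | step 8 | tert-butyl{[(2Z)-3-methylpenta-2,4-dien-1-yl]oxy}diphenylsilane | C=C/C(C)=C\CO[Si](c1ccccc1)(c1ccccc1)C(C)(C)C
F9 | step 8 | (3Z)-5-(tert-butyldiphenylsilyloxy)-3-methylpent-3-en-1-ol | OCC/C(C)=C\CO[Si](c1ccccc1)(c1ccccc1)C(C)(C)C
F10 | step 12 | 2ξ-(phenylsulfonyl)-6β-(triethylsilyloxy)-11-nordrim-7-en-9-one | O=C1C(C)=C[C@@H](O[Si](CC)(CC)CC)[C@H]2C(C)(C)CC(S(=O)(=O)c3ccccc3)C[C@]12C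
F11 | step 12 | (13Z)-15-(tert-butyldiphenylsilyloxy)-2ξ-(phenylsulfonyl)-6β-(triethylsilyloxy)labda-7,13-dien-9-ol (9-OH β) | O[C@@]1(CC/C(C)=C\CO[Si](c3ccccc3)(c3ccccc3)C(C)(C)C)C(C)=C[C@@H](O[Si](CC)(CC)CC)[C@H]2C(C)(C)CC(S(=O)(=O)c3ccccc3)C[C@]12C
F12 | step 12 | (13Z)-15-(tert-butyldiphenylsilyloxy)-2ξ-(phenylsulfonyl)-6β-(triethylsilyloxy)labda-8,13-dien-7-one | CC[Si](CC)(CC)O[C@@H]1C(=O)C(C)=C(CC/C(C)=C\CO[Si](c3ccccc3)(c3ccccc3)C(C)(C)C)[C@@]2(C)CC(S(=O)(=O)c3ccccc3)CC(C)(C)[C@H]12
F13 | step 12 | (13Z)-15-(tert-butyldiphenylsilyloxy)-6β-hydroxy-2ξ-(phenylsulfonyl)labda-8,13-dien-7-one | O[C@@H]1C(=O)C(C)=C(CC/C(C)=C\CO[Si](c3ccccc3)(c3ccccc3)C(C)(C)C)[C@@]2(C)CC(S(=O)(=O)c3ccccc3)CC(C)(C)[C@H]12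
A1 | alternative 1 | methyl (6E)-7,11-dimethyl-3-oxo-2-[2-(pivaloyloxy)ethyl]dodeca-6,10-dienoate | COC(=O)C(CCOC(=O)C(C)(C)C)C(=O)CC/C=C(\C)CCC=C(C)C
A2 | alternative 1 | trans-decalin β-keto ester (C8 ketone; C9 bears CO2Me and the 2-(pivaloyloxy)ethyl arm; 5α-H, 10β-CH3) | C1CC(=O)C(CCOC(=O)C(C)(C)C)(C(=O)OC)[C@@]2(C)CCCC(C)(C)[C@H]12
A3 | alternative 2 | 1-(trans-2,5-dimethylpyrrolidin-1-yl)-3-methyl-2-[2-(pivaloyloxy)ethyl]but-3-en-1-one (auxiliary as a single enantiomer, its stereocentres left unspecified in the SMILES) | CC(=C)C(CCOC(=O)C(C)(C)C)C(=O)N1C(C)CCC1C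
A4 | alternative 2 | 1,3,3-trimethylcyclohexene | CC1=CC(C)(C)CCC1
A5 | alternative 2 | cis-fused 2-isopropenylcyclobutanone (C6 ketone; C9 bears isopropenyl and the 2-(pivaloyloxy)ethyl arm) | O=C1C(CCOC(=O)C(C)(C)C)(C(C)=C)[C@@]2(C)CCCC(C)(C)[C@@H]12
A6 | alternative 3 | 2,6-dimethyl-1,4-benzoquinone | CC1=CC(=O)C=C(C)C1=O
A7 | alternative 3 | 4-methylpenta-1,3-diene | C=CC=C(C)C
A8 | alternative 3 | cis-fused 2,7-diene-6,9-dione adduct (labdane numbering) | O=C1C=C(C)C(=O)[C@@]2(C)CC=CC(C)(C)[C@@H]12
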